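**Plan**
- Retrosynthesis: the exocyclic C5=CBr2 bond is first taken back to a C5 hemiketal (C5–OH, CHBr2). The ring bond O1–C5 and the C3=C4 double bond are then cut together, giving 2-oxohexanoic acid (C2, C3, butyl) and 1,1,3-tribromoacetone (C4, C5, CBr2 carbon). The latter goes back to 1,3-dibromoacetone by one C–Br cut.
- Enabling feature: ring atom C5 is an enol-lactone carbon (O1–C5=CBr2), a masked ketone carbonyl 1,4 to the lactone carbonyl C2, and C3=C4 is the α,β-double bond of that ketone. The furanone ring is therefore the doubly dehydrated adduct of an α-keto acid and a bromomethyl ketone.
- Forward: bromination of 1,3-dibromoacetone, then an acid-mediated aldol condensation/lactolisation that builds the only ring with butyl and all three bromines in place, then dehydration of the hemiketal to the dibromomethylidene group.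
- Stereochemistry: none has to be set. The hemiketal centre of the intermediate forms as a racemate and is removed in the last step.

Key step: step 2

Remark: the target has no stereocentre, and its exocyclic C=C carries two bromines on one carbon, so it is achiral and has no E/Z isomer; "single enantiomer" is taken to mean the compound itself. 1,1,3-Tribromoacetone is a specialty chemical and is therefore made in step 1.

Step 1
Reactants: 1 1,3-dibromoacetone (1,3-dibromopropan-2-one)
Product: 2 1,1,3-tribromoacetone (1,1,3-tribromopropan-2-one)
Conditions: Br2 (0.95 equiv), cat. HBr, AcOH, 60 °C; fractional distillation in vacuo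
Reagents that add atoms: bromine, BrBr
Why: Acid-catalysed α-bromination of a ketone through its enol; both α-carbons of 1 are CH2Br, so the first substitution can only give 2, and a slight deficit of bromine with distillation should limit and remove tetrabromo products.

Step 2
Reactants: 3 2-oxohexanoic acid; 2 1,1,3-tribromoacetone
Product: 6 4-bromo-3-butyl-5-(dibromomethyl)-5-hydroxyfuran-2(5H)-one (racemic), via aldol adduct 4 (not isolated), via enone acid 5 (not isolated)
Conditions: 85 % H3PO4, 75 °C; 3 added slowly to 2 (3 equiv)
Reagents that add atoms: none
Why: Proposed new method: in the acid the CH2Br-side enol of 2 (BrCH=C(OH)CHBr2) should add to the protonated ketone carbonyl of 3 in an aldol addition to give 4, which loses its tertiary C3–OH and the C4–H α to the ketone by enol-assisted dehydration to the acylacrylic acid 5, which then closes by ring-chain tautomerism. The closest known reaction type is the acid-catalysed aldol condensation of glyoxylic or pyruvic acid with enolisable ketones to 5-hydroxyfuran-2(5H)-ones; new here is an α-bromoketone as the enol partner combined with an alkyl-substituted 2-oxo acid. The furanone ring closes by 5-exo-trig attack of the carboxyl oxygen on the C5 ketone carbon, favoured because the tetrasubstituted C3=C4 bond of 5 holds acid and acyl group cis (ring-chain behaviour as in mucobromic acid). The only new stereocentre, the hemiketal carbon C5 of 6, forms as a racemate without control and becomes sp2 in step 3. The step needs regioselectivity between the two α-carbons of 2 and cross- over self-condensation of 3: an adduct formed through the CHBr2 carbon cannot dehydrate and should revert by retro-aldol so that only the CH2Br pathway drains into 6, the hindered and weakly basic carbonyl of 2 is a poor acceptor, and slow addition of 3 to excess 2 keeps the second-order self-aldol of 3 slow. E/Z isomers of 5 should interconvert through rehydration to 4, so both reach 6.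

Step 3
Reactants: 6 4-bromo-3-butyl-5-(dibromomethyl)-5-hydroxyfuran-2(5H)-one
Product: 7 4-bromo-3-butyl-5-(dibromomethylidene)furan-2(5H)-one
Conditions: P2O5, CH2Cl2, reflux
Reagents that add atoms: none
Why: Dehydration of a 5-hydroxy-5-(halomethyl)furanone to the 5-(halomethylidene)furanone: the phosphorylated hemiketal hydroxyl leaves from C5 and the acidic CHBr2 proton is lost, giving the conjugated enol lactone; the vinylic and geminal bromines are inert to the anhydrous acid.

**Compound list**
1 | 1,3-dibromoacetone (1,3-dibromopropan-2-one) | BrCC(=O)CBr | starting material
2 | 1,1,3-tribromoacetone (1,1,3-tribromopropan-2-one) | BrCC(=O)C(Br)Br | intermediate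
3 | 2-oxohexanoic acid | CCCCC(=O)C(=O)O | starting material
4 | 3,5,5-tribromo-2-butyl-2-hydroxy-4-oxopentanoic acid (aldol adduct; racemic mixture of diastereomers) | CCCCC(O)(C(=O)O)C(Br)C(=O)C(Br)Br | intermediate
5 | (E)-3,5,5-tribromo-2-butyl-4-oxopent-2-enoic acid (enone acid; carboxyl cis to the acyl group) | CCCC/C(C(=O)O)=C(Br)/C(=O)C(Br)Br | intermediate
6 | 4-bromo-3-butyl-5-(dibromomethyl)-5-hydroxyfuran-2(5H)-one (racemic) | CCCCC1=C(Br)C(O)(C(Br)Br)OC1=O | intermediate
7 | 4-bromo-3-butyl-5-(dibromomethylidene)furan-2(5H)-one | CCCCC1=C(Br)C(=C(Br)Br)OC1=O | target

Total step count: 3
Longest linear sequence: 3 steps (1 → 2 → 6 → 7)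

**Steps most likely to fail**

1. Step 2 (proposed new method). The enol of 3 may react faster than the enol of 2, either with a second molecule of 3 or with the carbonyl of 2, so that self-condensation or a wrong-sense aldol outruns the wanted cross-condensation. The fallback uses known chemistry and fixes the roles of the partners; it sets out from 3 and returns at 6. Fischer esterification of 3 (EtOH, cat. H2SO4) gives ethyl 2-oxohexanoate F1. Wittig olefination of its activated ketone with commercial 1-(triphenylphosphoranylidene)propan-2-one in toluene at reflux gives ethyl 2-butyl-4-oxopent-2-enoate F2. Bromine (3 equiv) in AcOH with HBr catalysis, then warming to complete loss of HBr, should give ethyl 3,5,5-tribromo-2-butyl-4-oxopent-2-enoate F3, by addition–elimination at the C=C and twofold enol bromination of the methyl ketone. Hot aqueous H2SO4/AcOH then hydrolyses the ester, equilibrates the alkene geometry and closes the hemiketal to 6.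

2. Step 1. Bromination may run on past 2 or stop short of it, and HBr may scramble bromine between ketone molecules, leaving a mixture that is hard to fractionate. The fallback sets out from 1 and returns at 2. Compound 1 is converted with isopropenyl acetate and cat. TsOH (acetone distilled off) into 1,3-dibromoprop-1-en-2-yl acetate F4. One equivalent of bromine in CH2Cl2 at 0 °C adds to the enol double bond, and the adduct collapses with loss of acetyl bromide to 2. Because the enol is preformed in stoichiometric amount and the product does not enolise under these neutral conditions, a fourth bromine should not enter.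

3. Step 3. Ionisation at C5 may be slow because the lactone oxygen and two bromines destabilise the cation, giving incomplete dehydration, or the hemiketal may reopen and degrade on the acidic dehydrating agent. The fallback sets out from 6 and returns at 7. The hemiketal hydroxyl is acetylated (Ac2O, cat. H2SO4) to 3-bromo-4-butyl-2-(dibromomethyl)-5-oxo-2,5-dihydrofuran-2-yl acetate F5. Et3N in CH2Cl2 at 0 °C then removes the acidic CHBr2 proton and expels acetate, a base-mediated elimination in place of the acid dehydration, to give 7.

**Further compounds**
F1 | step 2 | ethyl 2-oxohexanoate | CCCCC(=O)C(=O)OCC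
F2 | step 2 | ethyl 2-butyl-4-oxopent-2-enoate (E/Z mixture) | CCCCC(C(=O)OCC)=CC(C)=O
F3 | step 2 | ethyl 3,5,5-tribromo-2-butyl-4-oxopent-2-enoate (E/Z mixture) | CCCCC(C(=O)OCC)=C(Br)C(=O)C(Br)Br
F4 | step 1 | 1,3-dibromoprop-1-en-2-yl acetate (E/Z mixture) | CC(=O)OC(=CBr)CBr
F5 | step 3 | 3-bromo-4-butyl-2-(dibromomethyl)-5-oxo-2,5-dihydrofuran-2-yl acetate (racemic) | CCCCC1=C(Br)C(OC(C)=O)(C(Br)Br)OC1=O
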